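**Retrosynthetic overview**

1. The last bond cut is the CH2 bridge between ring A (2-butanoylfilicinic acid) and ring B: the Mannich base of ring A alkylates the one free ring carbon of the ring B–ring C dimer.
2. The strategy rests on ring B: its three hydroxyl-bearing carbons C2, C4 and C6 are each ortho or para to the butanoyl carbonyl on C1. All three C–O bonds are therefore traced back to C–F bonds of a 2,4,6-trifluoroaryl ketone and made in one operation with benzyloxide.
3. The ring B–CH2–ring C bond is made before ring B carries any oxygen, by reductive Friedel–Crafts arylation of 3-butanoyl-2,4,6-trifluorobenzaldehyde with the ring C unit. Ring C enters already as its dibenzyl ether, so no ring C phenoxide ever sits next to the fluorinated ring and xanthene closure is excluded.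
4. No ring is built: rings B and C are bought benzene rings (2,4,6-trifluorobenzaldehyde, 2-methylphloroglucinol). Ring A arises from butanoylphloroglucinol by dearomatising gem-dimethylation. The target has no stereocentre.

Key step: step 8

**Remarks on the chemistry**

- Ring C unit: aspidinol has its free ring carbon between a hydroxyl and the methoxy group and would give the wrong ring C pattern. The target needs the isomer 1-(4,6-dihydroxy-2-methoxy-3-methylphenyl)butan-1-one (free carbon between the two hydroxyls, methoxy between methyl and butanoyl). It is used as its dibenzyl ether 11.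
- Assumption for step 8: the fluorines are taken to leave in the order para, then the open ortho, then the ortho fluorine flanked by the bridge. Any order converges on 17.
- Stoichiometry of step 8: benzyl alcohol 14 is charged in excess and half of it is converted into sodium benzyloxide by NaH; three equivalents of this benzyloxide end up in 17.
- Carbinol 12 is racemic; its stereocentre is removed within step 7.

**Route**

Step 1
Reactants: 1 2,4,6-trifluorobenzaldehyde
Product: 2 2-(2,4,6-trifluorophenyl)-1,3-dioxolane
Conditions: HOCH2CH2OH, p-TsOH (cat.), toluene, reflux, Dean–Stark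
Reagents that add atoms: ethane-1,2-diol, OCCO
Why: Acid-catalysed acetalisation with azeotropic removal of water masks the formyl group against the organolithium of step 2.

Step 2
Reactants: 2 2-(2,4,6-trifluorophenyl)-1,3-dioxolane; 3 N-methoxy-N-methylbutanamide
Product: 6 1-[3-(1,3-dioxolan-2-yl)-2,4,6-trifluorophenyl]butan-1-one, via aryllithium 4 (not isolated), via lithium hemiaminal adduct 5 (not isolated)
Conditions: n-BuLi, THF, −78 °C; then 3, −78 → −20 °C; sat. aq NH4Cl, 0 °C
Reagents that add atoms: none
Why: Ortho-lithiation occurs at the only kind of ring hydrogen (each lies between two fluorines, and the two are equivalent), and the Weinreb ketone synthesis stops at the chelated adduct 5, which should collapse to the ketone only on quenching.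

Step 3
Reactants: 6 1-[3-(1,3-dioxolan-2-yl)-2,4,6-trifluorophenyl]butan-1-one
Product: 7 3-butanoyl-2,4,6-trifluorobenzaldehyde
Conditions: 2 M HCl, THF, 50 °C
Reagents that add atoms: water, O
Why: Acid-catalysed acetal hydrolysis frees the aldehyde, while the ketone and the C–F bonds are inert to aqueous acid.

Step 4
Reactants: 8 2-methylbenzene-1,3,5-triol
Product: 9 1-(2,4,6-trihydroxy-3-methylphenyl)butan-1-one
Conditions: PrCOCl, AlCl3, PhNO2–CH2Cl2, 0 → 45 °C; then ice, aq HCl
Reagents that add atoms: butanoyl chloride, CCCC(=O)Cl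
Why: Friedel–Crafts C-acylation of a phloroglucinol (any aryl ester formed undergoes Fries rearrangement under AlCl3) can give only one ketone because the two free ring carbons of 8 are equivalent, and the acyl group deactivates the ring against a second acylation.

Step 5
Reactants: 9 1-(2,4,6-trihydroxy-3-methylphenyl)butan-1-one
Product: 10 1-[4,6-bis(benzyloxy)-2-hydroxy-3-methylphenyl]butan-1-one
Conditions: BnBr (2.1 equiv), K2CO3, DMF, 0 °C → rt
Reagents that add atoms: benzyl bromide, BrCc1ccccc1
Why: Williamson etherification should take the 4-hydroxyl (para to the carbonyl, not hydrogen-bonded) and then the 6-hydroxyl, while the 2-hydroxyl, pressed against the carbonyl by the neighbouring methyl group, holds the stronger hydrogen bond, is the more hindered and should stay free.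

Step 6
Reactants: 10 1-[4,6-bis(benzyloxy)-2-hydroxy-3-methylphenyl]butan-1-one
Product: 11 1-[4,6-bis(benzyloxy)-2-methoxy-3-methylphenyl]butan-1-one
Conditions: MeI, K2CO3, DMF, 50 °C
Reagents that add atoms: iodomethane, CI
Why: Williamson O-methylation of the remaining chelated phenol under more forcing conditions; carbonate is too weak to enolise the ketone, so C-methylation is not expected.

Step 7
Reactants: 7 3-butanoyl-2,4,6-trifluorobenzaldehyde; 11 1-[4,6-bis(benzyloxy)-2-methoxy-3-methylphenyl]butan-1-one
Product: 13 1-[3-{[2,6-bis(benzyloxy)-3-butanoyl-4-methoxy-5-methylphenyl]methyl}-2,4,6-trifluorophenyl]butan-1-one, via diaryl carbinol 12 (not isolated)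
Conditions: Et3SiH (3 equiv), CF3CO2H (10 equiv), CH2Cl2, 0 °C → rt
Reagents that add atoms: none
Why: Reductive Friedel–Crafts benzylation (hydroxyalkylation, then ionic hydrogenation): the sole free carbon of 11, ortho, ortho and para to three alkoxy groups, attacks the highly electrophilic aldehyde, carbinol 12 ionises to a cation stabilised by ring C and is reduced by the silane, and the two hindered ketones should be reduced much more slowly.

Step 8
Reactants: 13 1-[3-{[2,6-bis(benzyloxy)-3-butanoyl-4-methoxy-5-methylphenyl]methyl}-2,4,6-trifluorophenyl]butan-1-one; 14 benzyl alcohol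
Product: 17 1-[2,4,6-tris(benzyloxy)-3-{[2,6-bis(benzyloxy)-3-butanoyl-4-methoxy-5-methylphenyl]methyl}phenyl]butan-1-one, via monobenzyloxy difluoride 15 (not isolated), via bis(benzyloxy) monofluoride 16 (not isolated)
Conditions: 14 (10 equiv), NaH (5 equiv), THF, 0 °C, until H2 evolution ends; then 13 (1 equiv), DMSO, 20 °C, then 80 °C, argon
Reagents that add atoms: sodium benzyloxide, [Na+].[O-]Cc1ccccc1
Why: Each fluorine of ring B in 13 is ortho or para to the butanoyl carbonyl, so benzyloxide adds at the C–F carbon to give a Meisenheimer anion whose charge is carried onto the ketone oxygen, and loss of fluoride restores the arene, three times over through 15 and 16 (addition–elimination). The closest known reaction type is the exchange of fluoride for alkoxide on ortho- and para-fluoroaryl ketones and on polyfluoroarenes, here applied to all three positions of one crowded ring. No ring closes and no stereocentre forms; three equivalents of the sodium benzyloxide made in the flask from 14 are consumed, and the three C–O bonds of ring B are made in one operation. The step needs exhaustive substitution without damage to the two ketones: fluoride is the best leaving group for this mechanism and benzyloxide in DMSO is a small, strong nucleophile, the first exchange is run cold, where the electron-poor ring reacts fastest and cleavage of the aryl–acyl bond is least likely, and only the last fluorine, flanked on both sides and deactivated by two alkoxy groups, is forced by heating. Excess benzyl alcohol buffers the medium, so that enolates of the butanoyl groups stay in equilibrium with the ketones and do not switch off the activation, and hemiketal formation at the hindered carbonyls is reversible. A xanthene cannot form, because both ring C oxygens next to the bridge are already benzyl ethers and no phenoxide is present.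

Step 9
Reactants: 17 1-[2,4,6-tris(benzyloxy)-3-{[2,6-bis(benzyloxy)-3-butanoyl-4-methoxy-5-methylphenyl]methyl}phenyl]butan-1-one
Product: 18 1-[3-[(3-butanoyl-2,6-dihydroxy-4-methoxy-5-methylphenyl)methyl]-2,4,6-trihydroxyphenyl]butan-1-one
Conditions: H2 (1 atm), Pd/C (10% Pd), EtOAc–MeOH, rt
Reagents that add atoms: none
Why: Hydrogenolysis of the five aryl benzyl ethers over palladium; the ketones become hydrogen-bonded acylphloroglucinol carbonyls, which should resist hydrogenation under these mild conditions.

Step 10
Reactants: 19 1-(2,4,6-trihydroxyphenyl)butan-1-one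
Product: 20 2-butanoylfilicinic acid (2-butanoyl-3,5-dihydroxy-6,6-dimethylcyclohexa-2,4-dien-1-one, drawn as this enol form)
Conditions: MeI (2.2 equiv), NaOMe, MeOH, 0 °C → rt; then aq HCl
Reagents that add atoms: iodomethane, CI
Why: Dearomatising double C-methylation of the acylphloroglucinol anion, the classical route to acylfilicinic acids, puts both methyl groups on one ring carbon to give the gem-dimethyl trione enol, which should be separable from ring-methylated and over-methylated by-products.

Step 11
Reactants: 20 2-butanoylfilicinic acid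
Product: 21 2-butanoyl-4-[(dimethylamino)methyl]-3,5-dihydroxy-6,6-dimethylcyclohexa-2,4-dien-1-one
Conditions: CH2(NMe2)2 (1.1 equiv), CH2Cl2, 0 °C → rt
Reagents that add atoms: bis(dimethylamino)methane, CN(C)CN(C)C
Why: Mannich aminomethylation at the only nucleophilic carbon of the vinylogous acid 20, whose acidity ionises the aminal to the iminium ion.

Step 12
Reactants: 18 1-[3-[(3-butanoyl-2,6-dihydroxy-4-methoxy-5-methylphenyl)methyl]-2,4,6-trihydroxyphenyl]butan-1-one; 21 2-butanoyl-4-[(dimethylamino)methyl]-3,5-dihydroxy-6,6-dimethylcyclohexa-2,4-dien-1-one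
Product: 23 2-butanoyl-4-({3-butanoyl-5-[(3-butanoyl-2,6-dihydroxy-4-methoxy-5-methylphenyl)methyl]-2,4,6-trihydroxyphenyl}methyl)-3,5-dihydroxy-6,6-dimethylcyclohexa-2,4-dien-1-one (the target), via methylidene trione 22 (not isolated)
Conditions: 1,4-dioxane, 80 °C, argon; then dil. HCl
Reagents that add atoms: none
Why: Mannich-base alkylation: thermal loss of dimethylamine from 21 (retro-Michael elimination) should give the methylidene trione 22, a quinone-methide-type Michael acceptor that the single free ring B carbon of 18, lying between two hydroxyls, attacks in a conjugate addition followed by re-aromatisation.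

**Compound list**

1 | 2,4,6-trifluorobenzaldehyde | O=Cc1c(F)cc(F)cc1F | starting material
2 | 2-(2,4,6-trifluorophenyl)-1,3-dioxolane | Fc1cc(F)c(C2OCCO2)c(F)c1 | intermediate
3 | N-methoxy-N-methylbutanamide | CCCC(=O)N(C)OC | starting material
4 | [3-(1,3-dioxolan-2-yl)-2,4,6-trifluorophenyl]lithium | [Li]c1c(F)cc(F)c(C2OCCO2)c1F | intermediate (not isolated)
5 | lithium 1-[3-(1,3-dioxolan-2-yl)-2,4,6-trifluorophenyl]-1-[methoxy(methyl)amino]butan-1-olate | CCCC(O[Li])(N(C)OC)c1c(F)cc(F)c(C2OCCO2)c1F | intermediate (not isolated)
6 | 1-[3-(1,3-dioxolan-2-yl)-2,4,6-trifluorophenyl]butan-1-one | CCCC(=O)c1c(F)cc(F)c(C2OCCO2)c1F | intermediate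
7 | 3-butanoyl-2,4,6-trifluorobenzaldehyde | CCCC(=O)c1c(F)cc(F)c(C=O)c1F | intermediate
8 | 2-methylbenzene-1,3,5-triol | Cc1c(O)cc(O)cc1O | starting material
9 | 1-(2,4,6-trihydroxy-3-methylphenyl)butan-1-one | CCCC(=O)c1c(O)cc(O)c(C)c1O | intermediate
10 | 1-[4,6-bis(benzyloxy)-2-hydroxy-3-methylphenyl]butan-1-one | CCCC(=O)c1c(O)c(C)c(OCc2ccccc2)cc1OCc3ccccc3 | intermediate
11 | 1-[4,6-bis(benzyloxy)-2-methoxy-3-methylphenyl]butan-1-one | CCCC(=O)c1c(OC)c(C)c(OCc2ccccc2)cc1OCc3ccccc3 | intermediate
12 | 1-[3-{[2,6-bis(benzyloxy)-3-butanoyl-4-methoxy-5-methylphenyl](hydroxy)methyl}-2,4,6-trifluorophenyl]butan-1-one (racemic) | CCCC(=O)c1c(F)cc(F)c(C(O)c2c(OCc3ccccc3)c(C)c(OC)c(C(=O)CCC)c2OCc4ccccc4)c1F | intermediate (not isolated)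
13 | 1-[3-{[2,6-bis(benzyloxy)-3-butanoyl-4-methoxy-5-methylphenyl]methyl}-2,4,6-trifluorophenyl]butan-1-one | CCCC(=O)c1c(F)cc(F)c(Cc2c(OCc3ccccc3)c(C)c(OC)c(C(=O)CCC)c2OCc4ccccc4)c1F | intermediate
14 | benzyl alcohol | OCc1ccccc1 | starting material
15 | 1-[4-(benzyloxy)-3-{[2,6-bis(benzyloxy)-3-butanoyl-4-methoxy-5-methylphenyl]methyl}-2,6-difluorophenyl]butan-1-one | CCCC(=O)c1c(F)cc(OCc2ccccc2)c(Cc3c(OCc4ccccc4)c(C)c(OC)c(C(=O)CCC)c3OCc5ccccc5)c1F | intermediate (not isolated)
16 | 1-[4,6-bis(benzyloxy)-3-{[2,6-bis(benzyloxy)-3-butanoyl-4-methoxy-5-methylphenyl]methyl}-2-fluorophenyl]butan-1-one | CCCC(=O)c1c(OCc2ccccc2)cc(OCc3ccccc3)c(Cc4c(OCc5ccccc5)c(C)c(OC)c(C(=O)CCC)c4OCc6ccccc6)c1F | intermediate (not isolated)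
17 | 1-[2,4,6-tris(benzyloxy)-3-{[2,6-bis(benzyloxy)-3-butanoyl-4-methoxy-5-methylphenyl]methyl}phenyl]butan-1-one | CCCC(=O)c1c(OCc2ccccc2)cc(OCc3ccccc3)c(Cc4c(OCc5ccccc5)c(C)c(OC)c(C(=O)CCC)c4OCc6ccccc6)c1OCc7ccccc7 | intermediate
18 | 1-[3-[(3-butanoyl-2,6-dihydroxy-4-methoxy-5-methylphenyl)methyl]-2,4,6-trihydroxyphenyl]butan-1-one | CCCC(=O)c1c(O)cc(O)c(Cc2c(O)c(C)c(OC)c(C(=O)CCC)c2O)c1O | intermediate
19 | 1-(2,4,6-trihydroxyphenyl)butan-1-one | CCCC(=O)c1c(O)cc(O)cc1O | starting material
20 | 2-butanoylfilicinic acid (2-butanoyl-3,5-dihydroxy-6,6-dimethylcyclohexa-2,4-dien-1-one) | CCCC(=O)C1=C(O)C=C(O)C(C)(C)C1=O | intermediate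
21 | 2-butanoyl-4-[(dimethylamino)methyl]-3,5-dihydroxy-6,6-dimethylcyclohexa-2,4-dien-1-one | CCCC(=O)C1=C(O)C(CN(C)C)=C(O)C(C)(C)C1=O | intermediate
22 | 2-butanoyl-3-hydroxy-6,6-dimethyl-4-methylidenecyclohex-2-ene-1,5-dione | CCCC(=O)C1=C(O)C(=C)C(=O)C(C)(C)C1=O | intermediate (not isolated)
23 | 2-butanoyl-4-({3-butanoyl-5-[(3-butanoyl-2,6-dihydroxy-4-methoxy-5-methylphenyl)methyl]-2,4,6-trihydroxyphenyl}methyl)-3,5-dihydroxy-6,6-dimethylcyclohexa-2,4-dien-1-one | CCCC(=O)C1=C(O)C(Cc2c(O)c(Cc3c(O)c(C)c(OC)c(C(=O)CCC)c3O)c(O)c(C(=O)CCC)c2O)=C(O)C(C)(C)C1=O | target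

**Step count**

Total: 12 steps. Longest linear sequence: 7 steps (1, 2, 3, 7, 8, 9, 12; the ring C line 4, 5, 6, 7, 8, 9, 12 is equally long).

**Steps most likely to fail**

Step 8. The exchange may stall after one or two fluorines, because each alkoxy group makes the ring more electron-rich and turns the ketone further out of conjugation. The butanoyl groups may also be enolised, benzyloxide may attack the ring B carbonyl with loss of the acyl group, or it may transfer hydride to a ketone. The fallback leaves the fluorinated series and builds the ring B–ring C bridge by known phloroglucinol chemistry; it sets out from 11 and 19 and comes back at 18. Hydrogenolysis of 11 (H2, Pd/C, EtOAc) should give 1-(4,6-dihydroxy-2-methoxy-3-methylphenyl)butan-1-one F1. Aminomethylation of its only free ring carbon with bis(dimethylamino)methane should give the Mannich base 1-{5-[(dimethylamino)methyl]-4,6-dihydroxy-2-methoxy-3-methylphenyl}butan-1-one F2. Heating F2 with an excess of 19 in dioxane should release the ortho-quinone methide 4-butanoyl-5-hydroxy-3-methoxy-2-methyl-6-methylidenecyclohexa-2,4-dien-1-one F3, which one of the two equivalent free carbons of 19 should trap to give 18.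

Step 7. The silane may reduce a ketone to a methylene group, the acid may remove or shift a benzyl group from the electron-rich ring, or the aldehyde may be reduced before it is arylated. The fallback makes the bridge by cross-coupling; it sets out from 7 and 11 and comes back at 13. Selective reduction of the aldehyde of 7 (NaBH4, 0.3 equiv, EtOH, −78 °C) should give 1-[2,4,6-trifluoro-3-(hydroxymethyl)phenyl]butan-1-one F4, and PBr3 in CH2Cl2 should convert it into 1-[3-(bromomethyl)-2,4,6-trifluorophenyl]butan-1-one F5. Bromination of 11 at its free carbon (N-bromosuccinimide, MeCN, 0 °C) should give 1-[2,4-bis(benzyloxy)-3-bromo-6-methoxy-5-methylphenyl]butan-1-one F6. Zinc insertion into F5 (Zn dust, LiCl, THF) should give the benzylzinc bromide [(3-butanoyl-2,4,6-trifluorophenyl)methyl]zinc bromide F7, and Negishi coupling of F7 with F6 (Pd(OAc)2, SPhos, THF, 60 °C) should give 13.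

Step 5. The two ortho hydroxyls may be benzylated with poor site selectivity, giving the isomer with the free hydroxyl next to the ring hydrogen, and the free ring carbon may be C-benzylated. The fallback fixes the oxygen pattern on a symmetric ring and adds the methyl group afterwards; it sets out from 19 and comes back at 10. Dibenzylation of 19 (BnBr, 2 equiv, K2CO3, DMF), in which the two ortho hydroxyls are equivalent, should give 1-[2,4-bis(benzyloxy)-6-hydroxyphenyl]butan-1-one F8. Nuclear C-methylation of F8 ortho to the chelated hydroxyl (MeI, NaOMe, MeOH, reflux) should give 10.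

**Further compounds**

F1 | step 8 | 1-(4,6-dihydroxy-2-methoxy-3-methylphenyl)butan-1-one | CCCC(=O)c1c(OC)c(C)c(O)cc1O
F2 | step 8 | 1-{5-[(dimethylamino)methyl]-4,6-dihydroxy-2-methoxy-3-methylphenyl}butan-1-one | CCCC(=O)c1c(OC)c(C)c(O)c(CN(C)C)c1O
F3 | step 8 | 4-butanoyl-5-hydroxy-3-methoxy-2-methyl-6-methylidenecyclohexa-2,4-dien-1-one | CCCC(=O)C1=C(O)C(=C)C(=O)C(C)=C1OC
F4 | step 7 | 1-[2,4,6-trifluoro-3-(hydroxymethyl)phenyl]butan-1-one | CCCC(=O)c1c(F)cc(F)c(CO)c1F
F5 | step 7 | 1-[3-(bromomethyl)-2,4,6-trifluorophenyl]butan-1-one | CCCC(=O)c1c(F)cc(F)c(CBr)c1F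
F6 | step 7 | 1-[2,4-bis(benzyloxy)-3-bromo-6-methoxy-5-methylphenyl]butan-1-one | CCCC(=O)c1c(OC)c(C)c(OCc2ccccc2)c(Br)c1OCc3ccccc3
F7 | step 7 | [(3-butanoyl-2,4,6-trifluorophenyl)methyl]zinc bromide | CCCC(=O)c1c(F)cc(F)c(C[Zn]Br)c1F
F8 | step 5 | 1-[2,4-bis(benzyloxy)-6-hydroxyphenyl]butan-1-one | CCCC(=O)c1c(O)cc(OCc2ccccc2)cc1OCc3ccccc3
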